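We have one stirred vessel at constant volume and a single charge, entered in five ways.

| setting | Saturday's | Sunday's | dawn | autumn | spring | dusk | winter |
|---|---|---|---|---|---|---|---|
| starting material | 0.024 M | 0.024 M | 0.024 M | 0.024 M (fed, over 5.0 h) | 0.024 M (fed, over 20 h) | 0.024 M | 0.024 M |
| reagent | 3 equiv | 1.5 equiv | 3.00 equiv (in portions, 2, over 20 h) | 3.00 equiv | 3.00 equiv | 3.00 equiv | 3.00 equiv (fed, over 20 h) |
| remark | run made earlier | run made earlier | first portion at the start, last at 20 h | all else is in the flask from the start; the feed brings no volume worth counting | all else is in the flask from the start; the feed brings no volume worth counting | everything together at the start | all else is in the flask from the start; the feed brings no volume worth counting |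
| time |  |  | 25 h | 25 h | 25 h | 25 h | 25 h |

- the flask that comes out highest in amount of first product, in percent of the starting material charged, or "all alike" when all lie within 1.5 percentage points (dawn / autumn / spring / dusk / winter / all alike)
- first product at the end, in percent of the starting material charged, dawn
- first product at the end, in percent of the starting material charged, autumn
- first product at the end, in percent of the starting material charged, spring
- first product at the end, in percent of the starting material charged, dusk
- first product at the end, in percent of the starting material charged, winter

| run | time / h | first product / % | starting material / % |
|---|---|---|---|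
| Saturday's | 3.00 | 58.6 | 32.4 |
| Saturday's | 6.00 | 73.0 | 12.8 |
| Saturday's | 10.0 | 73.9 | 4.3 |
| Saturday's | 12.0 | 73.0 | 2.0 |
| Saturday's | 15.0 | 69.1 | 0.5 |
| Sunday's | 0.200 | 4.5 | 95.6 |
| Sunday's | 0.667 | 13.1 | 87.2 |
| Sunday's | 1.33 | 22.9 | 76.5 |
| Sunday's | 2.00 | 30.0 | 67.0 |
| Sunday's | 2.50 | 34.0 | 62.7 |

(readings scatter by 0.5 percentage points)

- a reading or a percentage of first product counts all its forms, free or not

What is neither starting material nor first product we call the lost share. In Saturday's run it stands at 25.0% after 12.0 h. Sunday's run has first product at 34.0% against Saturday's 73.0%, yet the ratio below barely moves. So we treat the active level of first product as held steady, and take the loss as following reagent-hours. Starting material also falls with reagent-hours, so the pace of reagent cancels. We define s, our selectivity factor, as the lost share per unit of ln(charged/left) of starting material: 6.39% from Saturday, 7.07% from Sunday's small loss, which has a scatter of 0.5 percentage points on each reading.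

First we turn the pace of reagent. With starting material in from the start, first product is the charge less what is left less s·ln(charged/left). It peaks where the share left equals s, at 76.0%. Dawn and winter can stop near there. With half of s left the line gives 74.8%. We take that as a rough level for dawn and winter, but how much starting material each leaves is not known here, so this line does not rank the two.

Next we turn the time. Dusk passes the peak. Saturday's lost share grows steadily from 10.0 h to 15.0 h, and carried on to 25 h that leaves dusk near 51.9%.

Last we turn the feed of starting material. Autumn's reagent stands as dusk's does, so we reckon it alike. Spring keeps reagent fuller for longer and ends with starting material unreacted, so we put it below dusk.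

The forecast, “assuming over-reaction needs reagent”, gives dawn 70%, autumn 59%, spring 65%, dusk 55% and winter 67%, with dawn highest.

Dawn gives 74.9%, higher than winter's 73.0%, autumn's 56.9%, dusk's 56.5% and spring's 50.9%.

    starting material + reagent → first product (k = 0.103 /M/min)
    reagent + first product → double product (k = 0.0528 /M/min)
    crystals ⇌ first product, rate k3*(cs3 - [first product]) while solid is left; crystals form when [first product] > cs3 (solubility = 2.80 mM, k = 0.0659 /min)

Dawn ends with 2.7% of its starting material left and 22.3% double product, and s on that share gives 23.1%. A neighbouring dawn with 1.20 equiv of reagent leaves 33.7%, for which s gives 6.95%, and that flask holds 6.46% double product.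

The runs come from a simulation for substances that don't exist; the scatter is artificial.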